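## Structural features

The target is 1β-[(E)-p-coumaroyloxy]polygodial, a drimane: a trans-fused decalin whose ring A (C1–C5, C10) and ring B (C5–C10) share the C5–C10 bond, with two methyls on C4 and an angular methyl on C10 (drimane numbering; C11 is the formyl carbon on C9, C12 the formyl carbon on C8; the same atom labels are used for all intermediates). Four stereocentres are present: C1 (R, equatorial β-acyloxy), the quaternary C10 (S) and C9 (R, β-formyl) are contiguous, and C5 (S, α-H) is next to C10. Ring B carries the 7-ene-11,12-dial: H9 is α to C11 and vinylogously α to C12, so the 9β-aldehyde epimerises with base and the ene-dial condenses with amines. O1 and C11 are peri (both equatorial, on C1 and C9, with C10 between them): a free 1-hydroxyl would close a lactol on the C11 aldehyde, and a free 11-hydroxyl can take over the acyl group. The acyl group is an (E)-4-hydroxycinnamate, labile to hydride and strong base, with a free phenol that does not tolerate activated-DMSO or hypervalent-iodine oxidants. The real difficulty is the oxygen on C1 directly beside the quaternary C10, in fixed relation to C9 and C5: polyene cyclisation of farnesyl chains and the sclareolide chiral pool both give drimanes with a bare C1. The key step exploits the C1–C10 bond of ring A: O1 and the 10-methyl are syn while the C10–C9 bond is anti to the C1–O bond, which is the signature of a C1–C10 epoxide opened at C10 with inversion by C9. C9 qualifies as that nucleophile because it is the α-carbon of the C11 carbonyl, and C7=C8–C12 is then the acrylate half of an alkylidenesuccinate, so the whole ene-dial carbon pattern can ride on the nucleophile.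

## Logic of the disconnections

22 to 21 to 20. The phenol O–H of 22 is traced to the aryl O–Si bond of 21, and the C11 and C12 carbonyls of 21 to the two CH2–O–Si groups of 20. This removes the ene-dial and the free phenol from all earlier intermediates. The forward steps must create both aldehydes in one operation, since an 11-hydroxyl beside a C12 aldehyde would close a lactol, and nothing basic enough to epimerise C9 may follow.

20 to 15 + 18. The ester C–O bond between O1 and the cinnamoyl carbonyl is cut. This is done while O1 is the only free hydroxyl, so no acyl migration to O11 is possible. The gain is a convergent union of the terpenoid core with the aryl acrylate. The demand is acylation of a secondary hydroxyl flanked by the quaternary C10.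

15 to 14 to 13. The two primary Si–O bonds are removed, then the C11–O and C12–O single bonds of 14 are taken back to the carbonyl groups of 13 (C11 as a lactone carbonyl bound to O1, C12 as a methyl ester). All three hydroxyls of 14 come from one reduction, and the two primary ones are distinguished from the hindered O1 by rate alone. The forward reduction must be 1,2 at the conjugated C12 ester.

13 to 11. The acyl bond C11–O1 of the lactone is cut and the C9 configuration is released. The peri relation of O1 and C11 is used as a lock: only a 9β-carboxyl can reach the 1β-oxygen, so C9 no longer needs reagent control. The forward step must equilibrate C9 and finally protonate the lactone dienolate at C9, not at C7.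

11 to 9 (key). The C9–C10 bond is cut and O1 is reconnected to C10 as an oxirane. Ring B, the quaternary centre and the C1 carbinol all disappear, leaving a monocyclic epoxide whose side chain is an alkylidenesuccinate. The forward step must deliver C-alkylation at the tertiary oxirane carbon with inversion, from a nucleophile tethered to C5, faster than rearrangement of the activated epoxide.

9 to 8. The two C–O bonds of the oxirane are cut to give the C1=C10 alkene. The only demand is face selectivity: the oxygen must enter syn to the C5 side chain.

8 to 5 + 6. The C7=C8 double bond is cut. The four carbons C8, C9, C11 and C12 come from 6 in one olefination. The (E) geometry is required, since it places C6 and C9 on the same side for ring closure.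

5 to 4 to 2. The C5–C6 bond is cut with a [3,3] shift of the alkene back from C1=C10 to C10=C5 and return of oxygen to C1. The C5 stereocentre, flanked by the quaternary C4, is traced to a secondary allylic carbinol. The forward rearrangement must be suprafacial so that the C1 configuration is copied to C5.

2 to 1. The C1–H bond is cut. The only stereocentre that needs an external chiral source is set by catalytic ketone reduction.

18 to 16. The aryl O–Si bond is cut; the forward step must leave the carboxyl free.

## Other disconnections considered

Alternative 1: the first idea is to cut C9–C10 and C7–C8, making ring B a Diels–Alder adduct. The forward key step is the thermal [4+2] reaction of the silyloxy diene A1 with dimethyl acetylenedicarboxylate to give adduct A2. The diene terminus C10 is fully substituted and sits beside the C1 stereocentre, so the cycloaddition should be slow, and its facial course would depend only on the conformational bias of one allylic silyloxy group. A2 carries its double bonds at C5=C6 and C8=C9, so C5 needs a later hydrogenation and C9 with the 7-ene a later deconjugation. That is three stereocentres from three unlinked events. In the chosen plan C1 and C10 are tied together by one stereospecific inversion and the 7-ene is delivered in place. The step counts are comparable, so the preference rests on stereochemical linkage, not length.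

Alternative 2: cut C4–C5 and C9–C10, closing both rings from an acyclic chain. The forward key step would be a hydrogen-atom-transfer-initiated radical bicyclisation (Fe(acac)3, PhSiH3) of trienone A3. The C4 radical would add to the enone at C5 and the resulting C10 α-keto radical to C9, giving bicyclic ketone A4. This is polarity-matched and short, but C5 forms first with no chiral element in the substrate, so A4 would be racemic. C1 also arrives as a ketone, C12 as a methyl needing later allylic oxidation, and the alkene position depends on an unselective termination. The chosen plan keeps absolute control and the correct oxidation pattern.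

Alternative 3: cut C5–C10 and C8–C9 in an intramolecular Diels–Alder reaction of trienal A5 to give adduct A6, closing both rings at once. The dienophile is a β,β-disubstituted enal that must form the quaternary C10 beside a tether bearing the C4 gem-dimethyl group, so the barrier should be high. Lewis acids that would lower it also threaten the allylic silyloxy group and the enal geometry, on which C9 and C10 depend. The alkene of A6 lies at C6=C7, and moving it into conjugation at the dialdehyde stage needs the basic conditions that epimerise C9. The chosen plan forms C10 from a tertiary oxirane carbon, where substitution helps ionisation.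

Key step: step 6

Assumption: 2,4,4-trimethylcyclohex-2-en-1-one (1) is treated as a catalogue compound; it is also the one-step annulation product of isobutyraldehyde and ethyl vinyl ketone.

## Steps

Step 1
Reactants: 1 2,4,4-trimethylcyclohex-2-en-1-one
Product: 2 (1R)-2,4,4-trimethylcyclohex-2-en-1-ol
Conditions: (S)-Me-CBS oxazaborolidine [(S)-1-methyl-3,3-diphenyltetrahydropyrrolo[1,2-c][1,3,2]oxazaborole] (10 mol %), BH3·SMe2, THF, −20 °C; MeOH
Reagents that add atoms: none
Why: Corey–Bakshi–Shibata reduction; the 2-methylvinyl arm acts as the large group, so hydride should be delivered to one face of the carbonyl to give the (R)-carbinol (the future C1), and only 1,2-reduction is expected.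

Step 2
Reactants: 2 (1R)-2,4,4-trimethylcyclohex-2-en-1-ol
Product: 4 ethyl 2-[(1S)-2,6,6-trimethylcyclohex-2-en-1-yl]acetate, via allyl ketene acetal 3 (not isolated)
Conditions: MeC(OEt)3, EtCO2H (cat.), 140 °C, EtOH distilled off
Reagents that add atoms: triethyl orthoacetate, CC(OCC)(OCC)OCC
Why: Johnson–Claisen rearrangement; the [3,3] shift is suprafacial across the ring allyl unit, so the new C5–C6 bond should form on the face that carried the C1–O bond and the alkene moves to C1=C10. Ester formation drives the bond formation beside the quaternary C4.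

Step 3
Reactants: 4 ethyl 2-[(1S)-2,6,6-trimethylcyclohex-2-en-1-yl]acetate
Product: 5 2-[(1S)-2,6,6-trimethylcyclohex-2-en-1-yl]acetaldehyde
Conditions: i-Bu2AlH, CH2Cl2, −78 °C; aq. sodium potassium tartrate
Reagents that add atoms: none
Why: Partial reduction of an ester through the tetrahedral aluminate, which is stable at −78 °C; the C5 stereocentre is β to the carbonyl and cannot epimerise.

Step 4
Reactants: 5 2-[(1S)-2,6,6-trimethylcyclohex-2-en-1-yl]acetaldehyde; 6 dimethyl maleate
Product: 8 dimethyl (2E)-2-{2-[(1S)-2,6,6-trimethylcyclohex-2-en-1-yl]ethylidene}butanedioate, via phosphorus ylide 7 (not isolated)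
Conditions: PPh3 and 6, PhMe, 23 °C; then 5, 80 °C
Reagents that add atoms: none
Why: Wittig olefination with the stabilised succinate ylide formed by phosphine addition to the maleate and proton shift. A stabilised ylide should give the (E)-alkylidenesuccinate, in which C6 is cis to the CH2CO2Me arm (C9), as ring closure requires.

Step 5
Reactants: 8 dimethyl (2E)-2-{2-[(1S)-2,6,6-trimethylcyclohex-2-en-1-yl]ethylidene}butanedioate
Product: 9 dimethyl (2E)-2-{2-[(1S,2S,6R)-1,3,3-trimethyl-7-oxabicyclo[4.1.0]heptan-2-yl]ethylidene}butanedioate
Conditions: mCPBA, NaHCO3, CH2Cl2, 0 °C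
Reagents that add atoms: mCPBA (3-chloroperoxybenzoic acid), OOC(=O)c1cccc(Cl)c1
Why: Prilezhaev epoxidation; the peracid should take the electron-rich trisubstituted ring alkene and leave the acrylate. The C5 side chain is expected to sit pseudoaxial (avoiding the 10-methyl) while the axial C4 methyl screens the opposite face, so oxygen should enter syn to the side chain, as known for 6-substituted 1,5,5-trimethylcyclohexenes of the α-ionone type.

Step 6
Reactants: 9 dimethyl (2E)-2-{2-[(1S,2S,6R)-1,3,3-trimethyl-7-oxabicyclo[4.1.0]heptan-2-yl]ethylidene}butanedioate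
Product: 11 dimethyl (1R,5S,10S)-1-hydroxydrim-7-ene-11,12-dioate as C9 epimer mixture, via trimethylsilyl ketene acetal 10 (not isolated)
Conditions: LiN(SiMe3)2, Me3SiCl, THF, −78 °C; then MeAlCl2, CH2Cl2 (0.01 M), −78 → −40 °C; aq. NaHCO3
Reagents that add atoms: none
Why: Epoxide-initiated cation–olefin cyclisation terminated by a silyl ketene acetal, i.e. an intramolecular Mukaiyama-type epoxide alkylation; the closest known type is the MeAlCl2-promoted cyclisation of epoxides onto silyl enol ethers. MeAlCl2 binds the oxirane oxygen, the C10–O bond lengthens with tertiary-cation character, and the nucleophilic C9 of 10 attacks C10 anti to the leaving oxygen, after which Me3Si is lost from the ester oxocarbenium ion. Ring B closes in a 6-exo-tet mode at C10 through an exocyclic enol carbon (6-(enolexo)-exo-tet), the cis C7=C8 bond holding C6 and C9 on the same side. C10 is set by inversion: oxygen leaves from the β face and C9 enters from the α face, so the methyl is pushed to the β face and the fusion becomes trans; a fully ionised C10 cation should give the same result, because the equatorial C5 chain reaches the α face through a chair-like ring B while the β face is screened by the departing aluminate and the axial C4 methyl. C1 keeps its C–O bond and therefore the β configuration fixed in step 5, and C5 is carried in from step 2. C9 is not controlled here and is corrected in step 7. The step needs C-alkylation at C10 to outrun 1,2-hydride shift, ring contraction and proton loss of the activated epoxide: the strongly nucleophilic ketene acetal held five atoms away, high dilution and low temperature are meant to secure this, and only C9 can reach C10 through a six-membered transition state (C7 would give a four-membered ring).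

Step 7
Reactants: 11 dimethyl (1R,5S,10S)-1-hydroxydrim-7-ene-11,12-dioate as C9 epimer mixture
Product: 13 methyl (1R,5S,9R,10S)-11-oxo-1,11-epoxydrim-7-en-12-oate (the γ-lactone between C11 and O1), via potassium dienolate 12 (not isolated)
Conditions: KOt-Bu (1.2 equiv), THF, 0 °C; then AcOH, −78 °C
Reagents that add atoms: none
Why: Base-mediated epimerisation and lactonisation followed by kinetic protonation of an extended enolate: reversible enolisation equilibrates C9, only the 9β-ester can be reached by the 1β-alkoxide, and the lactone is stored as the single dienolate 12 whatever the C9 epimer or alkene isomer it came from. Extended enolates protonate kinetically at the α-carbon (C9), and within the lactone C9 can only accept the proton on the α face, so H9α follows from ring geometry, not from reagent control.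

Step 8
Reactants: 13 methyl (1R,5S,9R,10S)-11-oxo-1,11-epoxydrim-7-en-12-oate
Product: 14 (1R,5S,9S,10S)-drim-7-ene-1,11,12-triol
Conditions: LiAlH4, THF, 0 °C
Reagents that add atoms: none
Why: Hydride reduction of the lactone and of the conjugated ester (1,2-addition) to the triol; no stereocentre is touched and C9 is no longer epimerisable (its descriptor changes only through substituent priorities).

Step 9
Reactants: 14 (1R,5S,9S,10S)-drim-7-ene-1,11,12-triol
Product: 15 (1R,5S,9S,10S)-11,12-bis(triethylsilyloxy)drim-7-en-1-ol
Conditions: Et3SiCl (2.1 equiv), imidazole, CH2Cl2, −20 → 0 °C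
Reagents that add atoms: chlorotriethylsilane, CC[Si](Cl)(CC)CC
Why: Silylation discriminates by rate: the two primary hydroxyls should react, while the secondary C1 hydroxyl beside the quaternary C10 stays free.

Step 10
Reactants: 16 (E)-4-hydroxycinnamic acid (p-coumaric acid)
Product: 18 (E)-3-[4-(tert-butyldimethylsilyloxy)phenyl]prop-2-enoic acid, via bis-silylated coumarate 17 (not isolated)
Conditions: t-BuMe2SiCl (2.3 equiv), imidazole, DMF, 23 °C; then AcOH, THF, H2O
Reagents that add atoms: tert-butyl(chloro)dimethylsilane, CC(C)(C)[Si](C)(C)Cl
Why: Persilylation followed by selective hydrolysis of the labile silyl ester; the aryl silyl ether should survive mild aqueous acid.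

Step 11
Reactants: 15 (1R,5S,9S,10S)-11,12-bis(triethylsilyloxy)drim-7-en-1-ol; 18 (E)-3-[4-(tert-butyldimethylsilyloxy)phenyl]prop-2-enoic acid
Product: 20 (1R,5S,9S,10S)-11,12-bis(triethylsilyloxy)drim-7-en-1-yl (E)-3-[4-(tert-butyldimethylsilyloxy)phenyl]prop-2-enoate, via Yamaguchi mixed anhydride 19 (not isolated)
Conditions: 18, 2,4,6-Cl3C6H2COCl, Et3N, THF, 23 °C; then 15, DMAP, PhMe, 60 °C
Reagents that add atoms: none
Why: Yamaguchi esterification; the acylpyridinium ion formed from the mixed anhydride and DMAP should acylate the hindered equatorial C1 hydroxyl, the only free hydroxyl, without touching a stereocentre or the (E)-alkene.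

Step 12
Reactants: 20 (1R,5S,9S,10S)-11,12-bis(triethylsilyloxy)drim-7-en-1-yl (E)-3-[4-(tert-butyldimethylsilyloxy)phenyl]prop-2-enoate
Product: 21 (1R,5S,9R,10S)-11,12-dioxodrim-7-en-1-yl (E)-3-[4-(tert-butyldimethylsilyloxy)phenyl]prop-2-enoate
Conditions: (COCl)2, DMSO, CH2Cl2, −78 → −35 °C; Et3N, −78 → 0 °C
Reagents that add atoms: none
Why: Swern oxidation applied directly to primary triethylsilyl ethers: chlorodimethylsulfonium chloride cleaves the primary Si–O bonds and the alkoxysulfonium ions collapse to aldehydes with Et3N. Both carbonyls form together, so no 11,12-lactol can arise; the low temperature protects C9 and the aryl silyl ether is inert.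

Step 13
Reactants: 21 (1R,5S,9R,10S)-11,12-dioxodrim-7-en-1-yl (E)-3-[4-(tert-butyldimethylsilyloxy)phenyl]prop-2-enoate
Product: 22 (1R,5S,9R,10S)-11,12-dioxodrim-7-en-1-yl (E)-3-(4-hydroxyphenyl)prop-2-enoate (CNP0187624.1)
Conditions: HF·pyridine, pyridine, THF, 0 °C
Reagents that add atoms: none
Why: Fluoride cleavage of the aryl silyl ether under buffered, weakly acidic conditions, under which neither C9 epimerisation nor ester cleavage is expected.

## Compound list

1 | 2,4,4-trimethylcyclohex-2-en-1-one | CC1=CC(C)(C)CCC1=O | starting material
2 | (1R)-2,4,4-trimethylcyclohex-2-en-1-ol | O[C@@H]1CCC(C)(C)C=C1C | intermediate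
3 | (1R)-2,4,4-trimethylcyclohex-2-en-1-yl 1-ethoxyethenyl ether (allyl ketene acetal) | C=C(OCC)O[C@@H]1CCC(C)(C)C=C1C | intermediate (not isolated)
4 | ethyl 2-[(1S)-2,6,6-trimethylcyclohex-2-en-1-yl]acetate | CCOC(=O)C[C@@H]1C(C)=CCCC1(C)C | intermediate
5 | 2-[(1S)-2,6,6-trimethylcyclohex-2-en-1-yl]acetaldehyde | O=CC[C@@H]1C(C)=CCCC1(C)C | intermediate
6 | dimethyl maleate | COC(=O)/C=C\C(=O)OC | starting material
7 | dimethyl 2-(triphenyl-λ5-phosphanylidene)butanedioate | COC(=O)CC(C(=O)OC)=P(c1ccccc1)(c1ccccc1)c1ccccc1 | intermediate (not isolated)
8 | dimethyl (2E)-2-{2-[(1S)-2,6,6-trimethylcyclohex-2-en-1-yl]ethylidene}butanedioate | COC(=O)C/C(=C\C[C@@H]1C(C)=CCCC1(C)C)C(=O)OC | intermediate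
9 | dimethyl (2E)-2-{2-[(1S,2S,6R)-1,3,3-trimethyl-7-oxabicyclo[4.1.0]heptan-2-yl]ethylidene}butanedioate (oxirane cis to the side chain) | COC(=O)C/C(=C\C[C@@H]1[C@]2(C)O[C@@H]2CCC1(C)C)C(=O)OC | intermediate
10 | methyl (2E)-4-methoxy-2-{2-[(1S,2S,6R)-1,3,3-trimethyl-7-oxabicyclo[4.1.0]heptan-2-yl]ethylidene}-4-[(trimethylsilyl)oxy]but-3-enoate | COC(O[Si](C)(C)C)=C/C(=C\C[C@@H]1[C@]2(C)O[C@@H]2CCC1(C)C)C(=O)OC | intermediate (not isolated)
11 | dimethyl (1R,5S,10S)-1-hydroxydrim-7-ene-11,12-dioate (1β-OH, 5α-H, 10β-CH3; C9 epimer mixture) | CC1(C)CC[C@@H](O)[C@]2(C)C(C(=O)OC)C(C(=O)OC)=CC[C@@H]12 | intermediate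
12 | potassium dienolate of 13 (C9=C11 enolate conjugated with C7=C8) | CC1(C)CC[C@@H](O3)[C@]2(C)C(=C3[O-])C(C(=O)OC)=CC[C@@H]12.[K+] | intermediate (not isolated)
13 | methyl (1R,5S,9R,10S)-11-oxo-1,11-epoxydrim-7-en-12-oate (γ-lactone C11 to O1; 9α-H) | CC1(C)CC[C@@H](O3)[C@]2(C)[C@@H](C3=O)C(C(=O)OC)=CC[C@@H]12 | intermediate
14 | (1R,5S,9S,10S)-drim-7-ene-1,11,12-triol | CC1(C)CC[C@@H](O)[C@]2(C)[C@@H](CO)C(CO)=CC[C@@H]12 | intermediate
15 | (1R,5S,9S,10S)-11,12-bis(triethylsilyloxy)drim-7-en-1-ol | CC1(C)CC[C@@H](O)[C@]2(C)[C@@H](CO[Si](CC)(CC)CC)C(CO[Si](CC)(CC)CC)=CC[C@@H]12 | intermediate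
16 | (E)-4-hydroxycinnamic acid | OC(=O)/C=C/c1ccc(O)cc1 | starting material
17 | tert-butyldimethylsilyl (E)-3-[4-(tert-butyldimethylsilyloxy)phenyl]prop-2-enoate | CC(C)(C)[Si](C)(C)OC(=O)/C=C/c1ccc(O[Si](C)(C)C(C)(C)C)cc1 | intermediate (not isolated)
18 | (E)-3-[4-(tert-butyldimethylsilyloxy)phenyl]prop-2-enoic acid | OC(=O)/C=C/c1ccc(O[Si](C)(C)C(C)(C)C)cc1 | intermediate
19 | (E)-3-[4-(tert-butyldimethylsilyloxy)phenyl]prop-2-enoic 2,4,6-trichlorobenzoic anhydride | O=C(/C=C/c1ccc(O[Si](C)(C)C(C)(C)C)cc1)OC(=O)c1c(Cl)cc(Cl)cc1Cl | intermediate (not isolated)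
20 | (1R,5S,9S,10S)-11,12-bis(triethylsilyloxy)drim-7-en-1-yl (E)-3-[4-(tert-butyldimethylsilyloxy)phenyl]prop-2-enoate | CC1(C)CC[C@@H](OC(=O)/C=C/c3ccc(O[Si](C)(C)C(C)(C)C)cc3)[C@]2(C)[C@@H](CO[Si](CC)(CC)CC)C(CO[Si](CC)(CC)CC)=CC[C@@H]12 | intermediate
21 | (1R,5S,9R,10S)-11,12-dioxodrim-7-en-1-yl (E)-3-[4-(tert-butyldimethylsilyloxy)phenyl]prop-2-enoate | CC1(C)CC[C@@H](OC(=O)/C=C/c3ccc(O[Si](C)(C)C(C)(C)C)cc3)[C@]2(C)[C@@H](C=O)C(C=O)=CC[C@@H]12 | intermediate
22 | (1R,5S,9R,10S)-11,12-dioxodrim-7-en-1-yl (E)-3-(4-hydroxyphenyl)prop-2-enoate | CC1(C)CC[C@@H](OC(=O)/C=C/c2ccc(O)cc2)[C@]2(C)[C@@H](C=O)C(C=O)=CC[C@@H]12 | target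

## Step count and least certain steps

Total step count: 13. Longest linear sequence: 12 (steps 1–9 and 11–13); step 10 is a one-step side branch.

Step 6 (key step). A 1,2-hydride shift or ring contraction of the activated epoxide (Meinwald-type rearrangement) or proton loss to an allylic alcohol may outrun C–C bond formation. The cause is that ring A must pass through a twist-boat-like geometry when a nucleophile tethered to C5 opens the oxirane at C10. Intermolecular Mukaiyama–Michael coupling of 10 and chloride transfer from aluminium are further losses.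

Step 5. Poor facial selectivity of the peracid: oxygen delivered anti to the side chain would carry the material into the 1-epi or cis-fused series in step 6. The fallback replaces reagent approach control by an intramolecular delivery; it sets out from 4 and comes back at 9. Saponification of 4 (LiOH) gives 2-[(1S)-2,6,6-trimethylcyclohex-2-en-1-yl]acetic acid F1. Iodolactonisation (I2, NaHCO3) gives (3aS,7S,7aS)-7-iodo-4,4,7a-trimethylhexahydro-1-benzofuran-2(3H)-one F2, in which the carboxylate oxygen has added to C10 on the side-chain face and iodine sits on C1 on the other face. NaOMe in MeOH opens the lactone, and the C10 alkoxide displaces iodide with inversion to give methyl 2-[(1S,2S,6R)-1,3,3-trimethyl-7-oxabicyclo[4.1.0]heptan-2-yl]acetate F3. i-Bu2AlH at −78 °C gives 2-[(1S,2S,6R)-1,3,3-trimethyl-7-oxabicyclo[4.1.0]heptan-2-yl]acetaldehyde F4, and the olefination of step 4 (PPh3 and 6) then gives 9.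

Step 7. Protonation of dienolate 12 at C7 instead of C9 would move the double bond into the C8=C9 position; incomplete equilibration of the 9α-ester before lactonisation is the other risk. The fallback uses a thermodynamic sink and then a photochemical deconjugation; it sets out from 11 and comes back at 13. DBU in hot toluene should convert 11 into the fully conjugated lactone methyl (1R,5S,10S)-11-oxo-1,11-epoxydrim-8-en-12-oate F5. Irradiation at 254 nm in the presence of a catalytic weak base (photoenolisation by γ-hydrogen abstraction, then α-protonation of the dienol) should move the double bond to C7=C8, the lactone again allowing only H9α, to give 13.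

Step 11. Slow acylation of the hindered C1 hydroxyl may let the mixed anhydride decay or allow silyl migration from O11 to O1 at 60 °C. The fallback builds the cinnamate on the alcohol; it sets out from 15 and comes back at 20. Acylation of 15 with the small diethylphosphonoacetic acid (carbodiimide, DMAP) gives (1R,5S,9S,10S)-11,12-bis(triethylsilyloxy)drim-7-en-1-yl 2-(diethoxyphosphoryl)acetate F6. A Horner–Wadsworth–Emmons reaction with 4-(tert-butyldimethylsilyloxy)benzaldehyde (LiCl, DBU, MeCN) gives the (E)-cinnamate 20.

Step 12. Incomplete Si–O cleavage at the hindered C11 silyl ether would give mono-aldehydes, and an 11-hydroxyl set free before oxidation could take over the acyl group from O1 or close a lactol. Epimerisation at C9 by the amine on warming is the third risk. The fallback separates deprotection from oxidation and avoids amine base; it sets out from 20 and comes back at 21. Pyridinium p-toluenesulfonate in MeOH removes both primary silyl groups under weakly acidic conditions to give (1R,5S,9S,10S)-11,12-dihydroxydrim-7-en-1-yl (E)-3-[4-(tert-butyldimethylsilyloxy)phenyl]prop-2-enoate F7. Dess–Martin periodinane buffered with NaHCO3 then oxidises both hydroxyls to give 21.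

## Further compounds

F1 | step 5 | 2-[(1S)-2,6,6-trimethylcyclohex-2-en-1-yl]acetic acid | OC(=O)C[C@@H]1C(C)=CCCC1(C)C
F2 | step 5 | (3aS,7S,7aS)-7-iodo-4,4,7a-trimethylhexahydro-1-benzofuran-2(3H)-one | CC1(C)CC[C@H](I)[C@@]2(C)OC(=O)C[C@@H]12
F3 | step 5 | methyl 2-[(1S,2S,6R)-1,3,3-trimethyl-7-oxabicyclo[4.1.0]heptan-2-yl]acetate | COC(=O)C[C@@H]1[C@]2(C)O[C@@H]2CCC1(C)C
F4 | step 5 | 2-[(1S,2S,6R)-1,3,3-trimethyl-7-oxabicyclo[4.1.0]heptan-2-yl]acetaldehyde | O=CC[C@@H]1[C@]2(C)O[C@@H]2CCC1(C)C
F5 | step 7 | methyl (1R,5S,10S)-11-oxo-1,11-epoxydrim-8-en-12-oate | CC1(C)CC[C@@H](O3)[C@]2(C)C(C3=O)=C(C(=O)OC)CC[C@@H]12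
F6 | step 11 | (1R,5S,9S,10S)-11,12-bis(triethylsilyloxy)drim-7-en-1-yl 2-(diethoxyphosphoryl)acetate | CC1(C)CC[C@@H](OC(=O)CP(=O)(OCC)OCC)[C@]2(C)[C@@H](CO[Si](CC)(CC)CC)C(CO[Si](CC)(CC)CC)=CC[C@@H]12
F7 | step 12 | (1R,5S,9S,10S)-11,12-dihydroxydrim-7-en-1-yl (E)-3-[4-(tert-butyldimethylsilyloxy)phenyl]prop-2-enoate | CC1(C)CC[C@@H](OC(=O)/C=C/c3ccc(O[Si](C)(C)C(C)(C)C)cc3)[C@]2(C)[C@@H](CO)C(CO)=CC[C@@H]12
A1 | alternative 1 | tert-butyl(dimethyl){[(1R)-2,4,4-trimethyl-3-vinylcyclohex-2-en-1-yl]oxy}silane | C=CC1=C(C)[C@H](O[Si](C)(C)C(C)(C)C)CCC1(C)C
A2 | alternative 1 | dimethyl (1R,10S)-1-(tert-butyldimethylsilyloxy)drima-5,8-diene-11,12-dioate | CC1(C)CC[C@@H](O[Si](C)(C)C(C)(C)C)[C@]2(C)C(C(=O)OC)=C(C(=O)OC)CC=C12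
A3 | alternative 2 | (2E,6E)-3,7,11-trimethyl-8-oxododeca-2,6,11-trien-1-yl acetate | C=C(C)CCC(=O)/C(C)=C/CC/C(C)=C/COC(C)=O
A4 | alternative 2 | 1-oxodrim-7-en-11-yl acetate (racemic; one enantiomer drawn, 5α-H, 9α-H, 10β-CH3) | CC1(C)CCC(=O)[C@]2(C)[C@@H](COC(C)=O)C(C)=CC[C@@H]12
A5 | alternative 3 | (2E,4R,8E,10E)-4,12-bis(tert-butyldimethylsilyloxy)-3,7,7-trimethyldodeca-2,8,10-trienal | O=C/C=C(\C)[C@H](O[Si](C)(C)C(C)(C)C)CCC(C)(C)/C=C/C=C/CO[Si](C)(C)C(C)(C)C
A6 | alternative 3 | 1β,12-bis(tert-butyldimethylsilyloxy)drim-6-en-11-al (5α-H, 8α-H, 9α-H, 10β-CH3) | CC1(C)CC[C@@H](O[Si](C)(C)C(C)(C)C)[C@]2(C)[C@@H](C=O)[C@@H](CO[Si](C)(C)C(C)(C)C)C=C[C@@H]12
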